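**Quick answer.** Stop the flask at about 6.00 min and expect 27.7 % target, because oak and birch both read highest there. Your hunch that more coupling partner gives more target holds in the readings: birch reaches 36.5 % and oak 19.2 %.

| setting | oak | birch | maple | flask |
|---|---|---|---|---|
| starting material | 0.10 M | 0.10 M | 0.050 M | 0.10 M |
| coupling partner | 0.090 M | 0.36 M | 0.18 M | 0.180 M |
| remark | run made earlier | run made earlier | run made earlier |  |
| time |  |  |  | 2.0 h |

| run | time / min | target / % | starting material / % |
|---|---|---|---|
| oak | 1.33 | 10.2 | 90.2 |
| oak | 3.00 | 18.4 | 81.9 |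
| oak | 6.00 | 19.2 | 69.9 |
| oak | 12.0 | 16.1 | 64.4 |
| oak | 25.0 | 7.1 | 56.0 |
| oak | 60.0 | 0.4 | 52.8 |
| oak | 120 | 0 | 52.5 |
| birch | 1.33 | 25.5 | 70.9 |
| birch | 3.00 | 34.8 | 57.2 |
| birch | 6.00 | 36.5 | 45.8 |
| birch | 12.0 | 26.7 | 36.4 |
| birch | 25.0 | 10.5 | 30.7 |
| birch | 60.0 | 0.6 | 23.0 |
| birch | 120 | 0 | 21.9 |
| maple | 1.33 | 15.6 | 82.2 |
| maple | 4.00 | 29.3 | 63.3 |
| maple | 12.0 | 26.2 | 46.1 |
| maple | 40.0 | 4.0 | 31.0 |
| maple | 120 | 1.5 | 24.1 |

(readings scatter by 1 percentage point)

* when, up to 2.0 h, the flask holds most target
* the amount of target, in percent of the starting material charged, at that time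



**Peak share.** Highest target reading over starting material converted by the last reading gives 0.404 in oak, 0.467 in birch and 0.386 in maple. Their mean, 0.419, is a reading I call the peak share, the best target per unit of starting material finally converted.

**My reckoning.** The flask has the starting material charge of oak and birch, and c(coupling partner) is twice oak's, with birch's twice the flask's. I therefore take the geometric mean of their leftovers, 33.9 % starting material. Multiplying the peak share by the 66.1 % of starting material that this counts as finally converted gives my figure.

**The check.** The forecast says 29 % at 0.09 h, holding that the flask “should behave much like maple”, and the flask gives 28.2 % at 5.69 min.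

    2 coupling partner → side product (k = 1.10 M⁻¹ min⁻¹)
    target → over-reaction product (k = 0.0960 min⁻¹)
    starting material + coupling partner → target (k = 1.10 M⁻¹ min⁻¹)

**The partner.** In the flask, the step to target uses coupling partner at 0.28 of the rate of its coupling with itself at the start and 0.56 at 0.0577 h; this limiting reagent is under a fiftieth of its charge at 0.624 h, and 35.8 % of the starting material stands at 2.00 h. The flask's best is a peak share of 0.439 of the 64.2 % converted by 2.00 h, and the neighbour charged with 0.11 M of coupling partner holds 22.0 % at its best, with 52.4 % converted by the same time, a peak share of 0.420.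

The earlier runs and the new flask were computed from invented constants, noise included.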